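**Strategy**

Everything rests on cutting the ring-fusion bond C8–C9 (labdane numbering) of the cis-fused oxadecalin, carbocyclic ring B and tetrahydropyran ring C. The key step exploits that the ring oxygen on C8 is 1,5 to C13: with C13 as an acyl carbon, ring C is a δ-lactone whose γ-carbon is C9. A chiral isothiourea turns an open-chain (E)-β,γ-unsaturated keto acid into a dienolate; C9 adds to the C8 methyl ketone and the alkoxide lactonises on C13, closing rings B and C and setting C8 and C9 in one operation. The precursor comes from ozonolytic opening of a cyclohexene template that fixed C5 and C10; both halves diverge later by Sharpless epoxidation.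

Key step: step 10

Numbering used throughout (labdane, for every intermediate and each half of the target): C8 = ring-fusion carbon with CH3-17 and the ring oxygen; C9 = ring-fusion CH; C10 = quaternary carbon with CH3-20 and C1H2–C2O2H; C5 = CH carrying C4(CH3)2–C3O2H; C6, C7 = ring B CH2; C11, C12 = ring C CH2; C13 = O-bearing quaternary carbon with CH3-16; C14, C15 = side chain.

Remark on the chemistry: the target is read as the ester of the C2 acid of the 13R vinyl half with O15 of the 13S,14R diol half. Both halves share the 5S,8S,9R,10R core (H9 and CH3-17 cis), so one core is made and C13 is set last. In steps 2 and 10 the antipode of the catalyst that leads to the drawn configuration is assumed.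

**Route**

Step 1
Reactants: 1 tert-butyl 2-methylpropanoate
Product: 3 1-tert-butoxy-2-methyl-1-(trimethylsilyloxy)prop-1-ene, via lithium ester enolate 2 (not isolated)
Conditions: LiN(iPr)2, THF, −78 °C; Me3SiCl, −78 °C → rt
Reagents that add atoms: chlorotrimethylsilane, C[Si](C)(C)Cl
Why: Kinetic deprotonation and O-silylation of the α,α-disubstituted ester enolate should give the silyl ketene acetal; no stereocentre is formed.

Step 2
Reactants: 4 2-methylcyclohex-2-en-1-one; 3 silyl ketene acetal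
Product: 5 tert-butyl 2-methyl-2-[(1S)-2-methyl-3-(trimethylsilyloxy)cyclohex-2-en-1-yl]propanoate
Conditions: 3,3-diphenyl-1-(o-tolyl)tetrahydro-1H,3H-pyrrolo[1,2-c][1,3,2]oxazaborole (20 mol%, single enantiomer) activated with HNTf2 (20 mol%), toluene, −40 °C; non-aqueous work-up
Reagents that add atoms: none
Why: Catalytic asymmetric Mukaiyama–Michael addition: the chiral oxazaborolidinium ion binds the enone carbonyl and shields one face of the β-carbon, so C5 (S) is set by the catalyst, and silyl transfer leaves the regiodefined C9=C10 silyl enol ether.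

Step 3
Reactants: 5 silyl enol ether; 6 tert-butyl bromoacetate
Product: 8 tert-butyl 2-[(1S,2R)-2-(2-tert-butoxy-2-oxoethyl)-2-methyl-3-oxocyclohexyl]-2-methylpropanoate, via lithium ketone enolate 7 (not isolated)
Conditions: MeLi, THF, 0 °C; then 6, DMPU, −78 → 0 °C
Reagents that add atoms: none
Why: MeLi cleaves the Si–O bond to the regiodefined lithium enolate, and C-alkylation by the α-bromo ester should occur anti to the neighbouring C(CH3)2CO2tBu group (substrate control), so the new quaternary C10 carries CH2CO2tBu trans to it.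

Step 4
Reactants: 8 ketone
Product: 10 tert-butyl 2-[(1S,2R,4RS)-2-(2-tert-butoxy-2-oxoethyl)-2,4-dimethyl-3-oxocyclohexyl]-2-methylpropanoate, via lithium enolate 9 (not isolated)
Conditions: LiN(iPr)2, THF, −78 °C; MeI, −78 → 0 °C
Reagents that add atoms: iodomethane, CI
Why: Enolate methylation on the only enolisable side (C8) brings in C17; the new centre becomes sp2 in step 5, so both epimers are carried on.

Step 5
Reactants: 10 methyl ketone
Product: 12 tert-butyl 2-[(1S,2R)-2-(2-tert-butoxy-2-oxoethyl)-2,4-dimethyl-3-(trifluoromethylsulfonyloxy)cyclohex-3-en-1-yl]-2-methylpropanoate, via potassium enolate 11 (not isolated)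
Conditions: KN(SiMe3)2, THF, −78 → 0 °C; PhNTf2, 0 °C → rt
Reagents that add atoms: N-phenylbis(trifluoromethanesulfonimide), O=S(=O)(N(c1ccccc1)S(=O)(=O)C(F)(F)F)C(F)(F)F
Why: O-Sulfonylation of the only possible enolate gives the C8=C9 enol triflate, as is usual for 2,2,6-trisubstituted cyclohexanones.

Step 6
Reactants: 12 enol triflate
Product: 13 tert-butyl 2-[(1S,2S)-2-(2-tert-butoxy-2-oxoethyl)-2,4-dimethylcyclohex-3-en-1-yl]-2-methylpropanoate
Conditions: Pd(OAc)2 (5 mol%), PPh3 (10 mol%), HCO2H, Bu3N, DMF, 60 °C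
Reagents that add atoms: none
Why: Palladium-catalysed formate reduction of the enol triflate (oxidative addition, formate-to-hydride transfer, reductive elimination) should give the trisubstituted C8=C9 alkene without touching the esters.

Step 7
Reactants: 13 cyclohexene
Product: 15 di-tert-butyl (3S,4R)-4-formyl-2,2,4-trimethyl-3-(3-oxobutyl)hexanedioate, via secondary ozonide 14 (not isolated)
Conditions: O3, CH2Cl2, −78 °C; Me2S, −78 °C → rt
Reagents that add atoms: ozone, [O-][O+]=O
Why: Ozonolysis (Criegee mechanism) of the only C=C bond opens the template ring between C8 and C9 to the methyl ketone and a non-enolisable aldehyde, so C5 and C10 are not at risk.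

Step 8
Reactants: 15 keto aldehyde; 16 (2-carboxyethyl)triphenylphosphonium bromide
Product: 17 (3Z,5S,6S)-5-(2-tert-butoxy-2-oxoethyl)-6-(1-tert-butoxy-2-methyl-1-oxopropan-2-yl)-5-methyl-9-oxodec-3-enoic acid
Conditions: 16, NaN(SiMe3)2 (2 equiv per 16), THF, −78 → 0 °C; then 15, −78 °C → rt; aq. NaH2PO4
Reagents that add atoms: none
Why: Wittig olefination with the non-stabilised carboxylate ylide should take the aldehyde much faster than the methyl ketone at −78 °C and give the (Z)-alkene under lithium-free kinetic control.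

Step 9
Reactants: 17 (Z)-acid
Product: 18 (3E,5S,6S)-5-(2-tert-butoxy-2-oxoethyl)-6-(1-tert-butoxy-2-methyl-1-oxopropan-2-yl)-5-methyl-9-oxodec-3-enoic acid
Conditions: PhSSPh (10 mol%), hν (365 nm), benzene, rt
Reagents that add atoms: none
Why: Reversible thiyl-radical addition–elimination equilibrates the alkene to the (E)-isomer, which is strongly favoured next to the quaternary C10, without moving the double bond.

Step 10
Reactants: 18 (E)-β,γ-unsaturated keto acid
Product: 20 di-tert-butyl ester of (5S,8S,9R,10R)-2,3-seco-14,15,16-trinorlabd-11-en-13,8-olide-2,3-dioic acid (cis-fused 5,6-dihydropyran-2-one on ring B), via mixed pivalic anhydride 19 (not isolated)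
Conditions: t-BuCOCl, iPr2NEt, CH2Cl2, 0 °C; then 3-isopropyl-2-phenyl-3,4-dihydro-2H-benzo[4,5]thiazolo[3,2-a]pyrimidine (10 mol%, single enantiomer), rt
Reagents that add atoms: none
Why: Proposed new method: the isothiourea is acylated by the mixed anhydride, iPr2NEt removes the doubly activated C12 proton, and the s-cis (E)-dienolate adds through its γ-carbon C9 to the tethered methyl ketone C8 while the new C8 alkoxide attacks the acyl carbon C13 and releases the catalyst (vinylogous aldol-lactonisation, a formal oxa-[4+2]). The closest known reactions are the nucleophile-catalysed aldol-lactonisation of keto acids to bicyclic β-lactones and the intermolecular [4+2] annulation of ammonium or azolium dienolates with activated ketones; new is the intramolecular γ-attack on an unactivated ketone. Ring B closes by 6-exo-trig attack of C9 on the C8 carbonyl and ring C by 6-exo-trig acyl substitution of O8 at C13. C9 is set by the dienolate face that the catalyst leaves open (antipode chosen so that C11 stands axial on the chair of the forming ring B, anti to the axial CH3-20, with both ester-bearing groups equatorial); C8 follows because, with C11 axial, only an equatorial ketone oxygen can reach C13, which makes the fusion cis (H9 and CH3-17 cis). The step needs γ- over α-attack (α-attack would demand an eight-membered ring), enolisation of the acyl isothiouronium but not of the ketone (only the former is acidic enough for iPr2NEt), and the (E)-C9=C11 geometry from step 9, since the (Z)-alkene would lead to the C8,C9-bis-epimer.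

Step 11
Reactants: 20 unsaturated lactone
Product: 21 di-tert-butyl ester of (5S,8S,9R,10R)-2,3-seco-14,15,16-trinorlabdan-13,8-olide-2,3-dioic acid
Conditions: H2 (1 atm), 10% Pd/C, EtOAc, rt
Reagents that add atoms: none
Why: Heterogeneous hydrogenation of the conjugated disubstituted C11=C12 bond; no stereocentre is formed and the tert-butyl esters persist.

Step 12
Reactants: 21 δ-lactone
Product: 22 di-tert-butyl (5S,8S,9R,10R)-8-hydroxy-13-oxo-14,15-dinor-2,3-secolabdane-2,3-dioate (in equilibrium with its lactol)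
Conditions: MeLi (1.05 equiv), THF, −78 °C; aq. NH4Cl at −78 °C
Reagents that add atoms: methyllithium, [Li]C
Why: Single addition of MeLi to the lactone: the tetrahedral lithium hemiketalate is stable at −78 °C and collapses only on work-up, and the lactone is more electrophilic than the hindered tert-butyl esters.

Step 13
Reactants: 22 hydroxy ketone; 23 triethyl phosphonoacetate
Product: 24 15-ethyl 2,3-di-tert-butyl (5S,8S,9R,10R,13E)-8-hydroxy-2,3-secolabd-13-ene-2,3,15-trioate
Conditions: NaH, 23, THF, 0 °C; then 22, 0 → 50 °C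
Reagents that add atoms: none
Why: Horner–Wadsworth–Emmons olefination of the methyl ketone should give mainly the (E)-trisubstituted enoate; the minor (Z)-isomer is removed by chromatography here or after step 14.

Step 14
Reactants: 24 enoate
Product: 25 di-tert-butyl (5S,8S,9R,10R,13E)-8,15-dihydroxy-2,3-secolabd-13-ene-2,3-dioate
Conditions: iBu2AlH, CH2Cl2, −78 °C; Rochelle salt work-up
Reagents that add atoms: none
Why: 1,2-Reduction of the ethyl ester by iBu2AlH at −78 °C, where the two hindered tert-butyl esters react much more slowly.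

Step 15
Reactants: 25 allylic alcohol
Product: 27 di-tert-butyl (5S,8S,9R,10R,13S,14R)-8,13-epoxy-14,15-dihydroxy-2,3-secolabdane-2,3-dioate, via 13R,14R epoxy alcohol 26 (not isolated)
Conditions: Ti(OiPr)4, D-(−)-diethyl tartrate, t-BuOOH, 4 Å MS, CH2Cl2, −20 °C; then camphor-10-sulfonic acid, 0 °C → rt
Reagents that add atoms: tert-butyl hydroperoxide, CC(C)(C)OO
Why: Sharpless asymmetric epoxidation (reagent control, D-tartrate gives the 13R,14R epoxide), then acid-promoted 6-exo-tet opening at the tertiary C13 by the C8 hydroxyl with inversion, which closes ring C with 13S and keeps 14R.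

Step 16
Reactants: 25 allylic alcohol
Product: 29 di-tert-butyl (5S,8S,9R,10R,13R,14S)-8,13-epoxy-14,15-dihydroxy-2,3-secolabdane-2,3-dioate, via 13S,14S epoxy alcohol 28 (not isolated)
Conditions: Ti(OiPr)4, L-(+)-diethyl tartrate, t-BuOOH, 4 Å MS, CH2Cl2, −20 °C; then camphor-10-sulfonic acid, 0 °C → rt
Reagents that add atoms: tert-butyl hydroperoxide, CC(C)(C)OO
Why: The same Sharpless epoxidation/6-exo-tet opening with the other tartrate gives the 13S,14S epoxide and, after inversion at C13, the 13R ring C (C14 is removed in step 17).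

Step 17
Reactants: 29 diol
Product: 30 di-tert-butyl (5S,8S,9R,10R,13R)-8,13-epoxy-2,3-secolabd-14-ene-2,3-dioate
Conditions: PPh3, imidazole, I2, toluene, 90 °C
Reagents that add atoms: none
Why: Garegg–Samuelsson deoxygenation: the primary iodide/secondary oxyphosphonium intermediate undergoes iodide-induced reductive elimination to the terminal alkene without involving C13.

Step 18
Reactants: 30 vinyl diester
Product: 32 (5S,8S,9R,10R,13R)-8,13-epoxy-2,3-secolabd-14-ene-2,3-dioic acid, via bis(trimethylsilyl) ester 31 (not isolated)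
Conditions: Me3SiOTf, 2,6-lutidine, CH2Cl2, 0 °C; aq. citric acid/THF
Reagents that add atoms: none
Why: Silyl triflate-mediated cleavage of tert-butyl esters (carbonyl O-silylation, loss of 2-methylpropene) under lutidine buffering; the ring oxygen between two quaternary carbons is too hindered to be silylated, which should spare the tertiary allylic ether.

Step 19
Reactants: 32 diacid; 27 diol
Product: 34 ester of the C2 carboxyl of 32 with O15 of 27 (C3 acid free, C14′ hydroxyl free, two tert-butyl esters), via cyclic anhydride 33 (not isolated)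
Conditions: N-(3-dimethylaminopropyl)-N′-ethylcarbodiimide hydrochloride, CH2Cl2, 0 °C → rt; then 27, 4-(dimethylamino)pyridine, rt
Reagents that add atoms: none
Why: Carbodiimide dehydration of the diacid to the seven-membered cyclic anhydride, then acyl-transfer-catalysed alcoholysis by the primary C15 hydroxyl at the less hindered CH2C(=O) carbonyl (C2); the pivaloyl-like C3 carbonyl and the hindered C14 hydroxyl should not compete.

Step 20
Reactants: 34 coupled di-tert-butyl ester
Product: 36 CNP0271961.3 (target), via tetrakis(trimethylsilyl) derivative 35 (not isolated)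
Conditions: Me3SiOTf, 2,6-lutidine, CH2Cl2, 0 °C; aq. citric acid/THF, rt
Reagents that add atoms: none
Why: The same tert-butyl ester cleavage as in step 18; the transient silyl groups on the acids and on the C14′ hydroxyl are lost on mildly acidic aqueous work-up, which does not hydrolyse the alkyl ester link.

**Compound list**

1 | tert-butyl 2-methylpropanoate | CC(C)C(=O)OC(C)(C)C | starting material
2 | lithium 1-tert-butoxy-2-methylprop-1-en-1-olate | [Li+].[O-]C(OC(C)(C)C)=C(C)C | intermediate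
3 | 1-tert-butoxy-2-methyl-1-(trimethylsilyloxy)prop-1-ene | CC(C)=C(OC(C)(C)C)O[Si](C)(C)C | intermediate
4 | 2-methylcyclohex-2-en-1-one | CC1=CCCCC1=O | starting material
5 | tert-butyl 2-methyl-2-[(1S)-2-methyl-3-(trimethylsilyloxy)cyclohex-2-en-1-yl]propanoate | CC1=C(O[Si](C)(C)C)CCC[C@@H]1C(C)(C)C(=O)OC(C)(C)C | intermediate
6 | tert-butyl bromoacetate | BrCC(=O)OC(C)(C)C | starting material
7 | lithium enolate from 5 (C9=C10 enolate) | CC1=C([O-])CCC[C@@H]1C(C)(C)C(=O)OC(C)(C)C.[Li+] | intermediate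
8 | tert-butyl 2-[(1S,2R)-2-(2-tert-butoxy-2-oxoethyl)-2-methyl-3-oxocyclohexyl]-2-methylpropanoate | O=C1[C@](C)(CC(=O)OC(C)(C)C)[C@@H](C(C)(C)C(=O)OC(C)(C)C)CCC1 | intermediate
9 | lithium enolate of 8 (C8=C9 enolate) | [Li+].[O-]C=1[C@](C)(CC(=O)OC(C)(C)C)[C@@H](C(C)(C)C(=O)OC(C)(C)C)CCC=1 | intermediate
10 | tert-butyl 2-[(1S,2R,4RS)-2-(2-tert-butoxy-2-oxoethyl)-2,4-dimethyl-3-oxocyclohexyl]-2-methylpropanoate | O=C1[C@](C)(CC(=O)OC(C)(C)C)[C@@H](C(C)(C)C(=O)OC(C)(C)C)CCC1C | intermediate
11 | potassium enolate of 10 | [K+].[O-]C=1[C@](C)(CC(=O)OC(C)(C)C)[C@@H](C(C)(C)C(=O)OC(C)(C)C)CCC=1C | intermediate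
12 | enol triflate: tert-butyl 2-[(1S,2R)-2-(2-tert-butoxy-2-oxoethyl)-2,4-dimethyl-3-(trifluoromethylsulfonyloxy)cyclohex-3-en-1-yl]-2-methylpropanoate | CC1=C(OS(=O)(=O)C(F)(F)F)[C@](C)(CC(=O)OC(C)(C)C)[C@@H](C(C)(C)C(=O)OC(C)(C)C)CC1 | intermediate
13 | tert-butyl 2-[(1S,2S)-2-(2-tert-butoxy-2-oxoethyl)-2,4-dimethylcyclohex-3-en-1-yl]-2-methylpropanoate | CC1=C[C@](C)(CC(=O)OC(C)(C)C)[C@@H](C(C)(C)C(=O)OC(C)(C)C)CC1 | intermediate
14 | secondary ozonide of 13 (1,2,4-trioxolane bridging C8 and C9) | CC12CC[C@H](C(C)(C)C(=O)OC(C)(C)C)[C@@](C)(CC(=O)OC(C)(C)C)C(OO1)O2 | intermediate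
15 | di-tert-butyl (3S,4R)-4-formyl-2,2,4-trimethyl-3-(3-oxobutyl)hexanedioate | CC(=O)CC[C@H](C(C)(C)C(=O)OC(C)(C)C)[C@@](C)(CC(=O)OC(C)(C)C)C=O | intermediate
16 | (2-carboxyethyl)triphenylphosphonium bromide | OC(=O)CC[P+](c1ccccc1)(c1ccccc1)c1ccccc1.[Br-] | starting material
17 | (3Z,5S,6S)-5-(2-tert-butoxy-2-oxoethyl)-6-(1-tert-butoxy-2-methyl-1-oxopropan-2-yl)-5-methyl-9-oxodec-3-enoic acid | CC(=O)CC[C@H](C(C)(C)C(=O)OC(C)(C)C)[C@@](C)(CC(=O)OC(C)(C)C)/C=C\CC(=O)O | intermediate
18 | (3E,5S,6S)-isomer of 17 | CC(=O)CC[C@H](C(C)(C)C(=O)OC(C)(C)C)[C@@](C)(CC(=O)OC(C)(C)C)/C=C/CC(=O)O | intermediate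
19 | mixed anhydride of 18 with pivalic acid | CC(=O)CC[C@H](C(C)(C)C(=O)OC(C)(C)C)[C@@](C)(CC(=O)OC(C)(C)C)/C=C/CC(=O)OC(=O)C(C)(C)C | intermediate
20 | di-tert-butyl ester of (5S,8S,9R,10R)-2,3-seco-14,15,16-trinorlabd-11-en-13,8-olide-2,3-dioic acid | O=C1C=C[C@@H]2[C@](C)(CC(=O)OC(C)(C)C)[C@@H](C(C)(C)C(=O)OC(C)(C)C)CC[C@]2(C)O1 | intermediate
21 | 11,12-dihydro derivative of 20 (saturated δ-lactone) | O=C1CC[C@@H]2[C@](C)(CC(=O)OC(C)(C)C)[C@@H](C(C)(C)C(=O)OC(C)(C)C)CC[C@]2(C)O1 | intermediate
22 | di-tert-butyl (5S,8S,9R,10R)-8-hydroxy-13-oxo-14,15-dinor-2,3-secolabdane-2,3-dioate | CC(=O)CC[C@@H]1[C@](C)(CC(=O)OC(C)(C)C)[C@@H](C(C)(C)C(=O)OC(C)(C)C)CC[C@]1(C)O | intermediate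
23 | triethyl phosphonoacetate | CCOC(=O)CP(=O)(OCC)OCC | starting material
24 | 15-ethyl 2,3-di-tert-butyl (5S,8S,9R,10R,13E)-8-hydroxy-2,3-secolabd-13-ene-2,3,15-trioate | CCOC(=O)/C=C(\C)CC[C@@H]1[C@](C)(CC(=O)OC(C)(C)C)[C@@H](C(C)(C)C(=O)OC(C)(C)C)CC[C@]1(C)O | intermediate
25 | di-tert-butyl (5S,8S,9R,10R,13E)-8,15-dihydroxy-2,3-secolabd-13-ene-2,3-dioate | OC/C=C(\C)CC[C@@H]1[C@](C)(CC(=O)OC(C)(C)C)[C@@H](C(C)(C)C(=O)OC(C)(C)C)CC[C@]1(C)O | intermediate
26 | (13R,14R)-13,14-epoxide of 25 | OC[C@H]1O[C@]1(C)CC[C@@H]2[C@](C)(CC(=O)OC(C)(C)C)[C@@H](C(C)(C)C(=O)OC(C)(C)C)CC[C@]2(C)O | intermediate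
27 | di-tert-butyl (5S,8S,9R,10R,13S,14R)-8,13-epoxy-14,15-dihydroxy-2,3-secolabdane-2,3-dioate | OC[C@@H](O)[C@]1(C)CC[C@@H]2[C@](C)(CC(=O)OC(C)(C)C)[C@@H](C(C)(C)C(=O)OC(C)(C)C)CC[C@]2(C)O1 | intermediate
28 | (13S,14S)-13,14-epoxide of 25 | OC[C@@H]1O[C@@]1(C)CC[C@@H]2[C@](C)(CC(=O)OC(C)(C)C)[C@@H](C(C)(C)C(=O)OC(C)(C)C)CC[C@]2(C)O | intermediate
29 | di-tert-butyl (5S,8S,9R,10R,13R,14S)-8,13-epoxy-14,15-dihydroxy-2,3-secolabdane-2,3-dioate | OC[C@H](O)[C@@]1(C)CC[C@@H]2[C@](C)(CC(=O)OC(C)(C)C)[C@@H](C(C)(C)C(=O)OC(C)(C)C)CC[C@]2(C)O1 | intermediate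
30 | di-tert-butyl (5S,8S,9R,10R,13R)-8,13-epoxy-2,3-secolabd-14-ene-2,3-dioate | C=C[C@@]1(C)CC[C@@H]2[C@](C)(CC(=O)OC(C)(C)C)[C@@H](C(C)(C)C(=O)OC(C)(C)C)CC[C@]2(C)O1 | intermediate
31 | bis(trimethylsilyl) ester of 32 | C=C[C@@]1(C)CC[C@@H]2[C@](C)(CC(=O)O[Si](C)(C)C)[C@@H](C(C)(C)C(=O)O[Si](C)(C)C)CC[C@]2(C)O1 | intermediate
32 | (5S,8S,9R,10R,13R)-8,13-epoxy-2,3-secolabd-14-ene-2,3-dioic acid | C=C[C@@]1(C)CC[C@@H]2[C@](C)(CC(=O)O)[C@@H](C(C)(C)C(=O)O)CC[C@]2(C)O1 | intermediate
33 | cyclic 2,3-anhydride of 32 (seven-membered) | C=C[C@@]1(C)CC[C@@H]2[C@]3(C)CC(=O)OC(=O)C(C)(C)[C@H]3CC[C@]2(C)O1 | intermediate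
34 | C2 ester of 32 with O15 of 27 | C=C[C@@]1(C)CC[C@@H]2[C@](C)(CC(=O)OC[C@@H](O)[C@]3(C)CC[C@@H]4[C@](C)(CC(=O)OC(C)(C)C)[C@@H](C(C)(C)C(=O)OC(C)(C)C)CC[C@]4(C)O3)[C@@H](C(C)(C)C(=O)O)CC[C@]2(C)O1 | intermediate
35 | tetrakis(trimethylsilyl) derivative (three silyl esters, 14′-silyl ether) | C=C[C@@]1(C)CC[C@@H]2[C@](C)(CC(=O)OC[C@@H](O[Si](C)(C)C)[C@]3(C)CC[C@@H]4[C@](C)(CC(=O)O[Si](C)(C)C)[C@@H](C(C)(C)C(=O)O[Si](C)(C)C)CC[C@]4(C)O3)[C@@H](C(C)(C)C(=O)O[Si](C)(C)C)CC[C@]2(C)O1 | intermediate
36 | CNP0271961.3 | C=C[C@@]1(C)CC[C@@H]2[C@](C)(CC(=O)OC[C@@H](O)[C@]3(C)CC[C@@H]4[C@](C)(CC(=O)O)[C@@H](C(C)(C)C(=O)O)CC[C@]4(C)O3)[C@@H](C(C)(C)C(=O)O)CC[C@]2(C)O1 | target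

**Step count and risks**

Total: 20 steps. Longest linear sequence: 19 steps (steps 1–14 and 16–20, from tert-butyl 2-methylpropanoate); step 15 is the side branch.

Steps most likely to fail:

1. Step 10 (proposed new method). The dienolate may be reprotonated into the conjugated acid, or consumed through ketene-type oligomers, faster than its hindered γ-carbon reaches the ketone. The catalyst may also fail to override the substrate's own facial preference at C9, so that C11 ends equatorial and a trans-fused lactone forms. The fallback uses known chemistry, leaves the route at 15 and comes back at 22. Wittig reaction of 15 with Ph3P=CHOMe gives the enol ether F1, aqueous acid gives the homologated keto aldehyde F2, and Pinnick oxidation gives the keto acid F3. Nucleophile-catalysed aldol-lactonisation of F3 (2-chloro-1-methylpyridinium iodide, iPr2NEt, the same isothiourea, CH2Cl2) closes ring B through the same C8–C9 bond as the bicyclic β-lactone F4; its four-membered ring forces O8 and C11 cis. iBu2AlH at −78 °C opens F4 to the β-hydroxy aldehyde F5, Ph3P=CHCOCH3 gives the enone F6, and hydrogenation over Pd/C gives 22.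

2. Step 2. The oxazaborolidinium ion may discriminate the faces of an α-methyl enone poorly, or achiral silyl-cation catalysis may compete, so that C5 is formed with low enantiomeric purity. The fallback leaves from 1 and 4 and comes back at 8. The lithium enolate 2 adds 1,4 to 4 in THF/DMPU (−78 → −20 °C) to give the racemic ketone enolate, that is 7 together with its antipode F7, which is alkylated in the same flask with 6. Racemic 8, that is 8 together with its antipode F8, is then resolved by preparative chromatography on a chiral stationary phase, and 8 goes on to step 4.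

3. Step 20. The silyl triflate may ionise the tertiary allylic C13–O bond of the vinyl half before both tert-butyl esters are gone, with loss of the C13 configuration or opening of ring C. The fallback leaves from 27 and comes back at 36. The tert-butyl esters of 27 are removed first with CF3CO2H/CH2Cl2, where no allylic ether is present (trifluoroacetates cleaved with K2CO3/MeOH), to give the diacid diol F9. Allyl bromide/KHCO3 in DMF converts F9 into the diallyl ester F10. Coupling of F10 with 32 as in step 19 (through 33) gives the coupled diallyl ester F11, and Pd(PPh3)4/morpholine in THF removes both allyl groups under neutral conditions to give 36.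

Further compounds
F1 | step 10 | methyl enol ether from 15 (E/Z mixture at the new C=C) | CC(=O)CC[C@H](C(C)(C)C(=O)OC(C)(C)C)[C@@](C)(CC(=O)OC(C)(C)C)C=COC
F2 | step 10 | homologated keto aldehyde (C10–CH2–CHO) | CC(=O)CC[C@H](C(C)(C)C(=O)OC(C)(C)C)[C@@](C)(CC(=O)OC(C)(C)C)CC=O
F3 | step 10 | keto acid (C10–CH2–CO2H) | CC(=O)CC[C@H](C(C)(C)C(=O)OC(C)(C)C)[C@@](C)(CC(=O)OC(C)(C)C)CC(=O)O
F4 | step 10 | cis-fused bicyclic β-lactone (O8–C11 lactone on ring B) | O=C1O[C@@]2(C)CC[C@H](C(C)(C)C(=O)OC(C)(C)C)[C@@](C)(CC(=O)OC(C)(C)C)[C@@H]12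
F5 | step 10 | β-hydroxy aldehyde (8-hydroxy-11-al) | O=C[C@@H]1[C@](C)(CC(=O)OC(C)(C)C)[C@@H](C(C)(C)C(=O)OC(C)(C)C)CC[C@]1(C)O
F6 | step 10 | (E)-enone, 11,12-didehydro derivative of 22 | CC(=O)/C=C/[C@@H]1[C@](C)(CC(=O)OC(C)(C)C)[C@@H](C(C)(C)C(=O)OC(C)(C)C)CC[C@]1(C)O
F7 | step 2 | antipode of lithium enolate 7 | CC1=C([O-])CCC[C@H]1C(C)(C)C(=O)OC(C)(C)C.[Li+]
F8 | step 2 | antipode of ketone 8 | O=C1[C@@](C)(CC(=O)OC(C)(C)C)[C@H](C(C)(C)C(=O)OC(C)(C)C)CCC1
F9 | step 20 | (5S,8S,9R,10R,13S,14R)-8,13-epoxy-14,15-dihydroxy-2,3-secolabdane-2,3-dioic acid | OC[C@@H](O)[C@]1(C)CC[C@@H]2[C@](C)(CC(=O)O)[C@@H](C(C)(C)C(=O)O)CC[C@]2(C)O1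
F10 | step 20 | diallyl ester of F9 | OC[C@@H](O)[C@]1(C)CC[C@@H]2[C@](C)(CC(=O)OCC=C)[C@@H](C(C)(C)C(=O)OCC=C)CC[C@]2(C)O1
F11 | step 20 | C2 ester of 32 with O15 of F10 | C=C[C@@]1(C)CC[C@@H]2[C@](C)(CC(=O)OC[C@@H](O)[C@]3(C)CC[C@@H]4[C@](C)(CC(=O)OCC=C)[C@@H](C(C)(C)C(=O)OCC=C)CC[C@]4(C)O3)[C@@H](C(C)(C)C(=O)O)CC[C@]2(C)O1
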